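Starting material at 40.0 h stands at 45.7% in gamma and 44.2% in epsilon, but target goes from 8.6% to 12.4%, a factor of 1.44, while catalyst charged minus impurity charged goes from 0.309 mM to 0.620 mM, a factor of 2.01.

in all of them: starting material 0.40 M
- gamma: free catalyst 0.40 mM; impurity 91 µM; run made earlier
- alpha: free catalyst 0.60 mM; impurity 91 µM; run made earlier
- epsilon: free catalyst 0.80 mM; impurity 180 µM; run made earlier
- flask: free catalyst 0.80 mM; impurity 91 µM; time 2.5 d

| run | time / h | target / % | isomer of the product / % | starting material / % |
|---|---|---|---|---|
| gamma | 5.00 | 3.3 | 0 | 89.3 |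
| gamma | 12.0 | 4.7 | 2.4 | 77.7 |
| gamma | 25.0 | 6.7 | 4.0 | 60.4 |
| gamma | 40.0 | 8.6 | 7.1 | 45.7 |
| alpha | 3.00 | 2.5 | 0.7 | 92.1 |
| alpha | 6.00 | 4.3 | 0.6 | 85.6 |
| alpha | 15.0 | 7.1 | 3.1 | 71.8 |
| alpha | 40.0 | 11.3 | 8.1 | 45.5 |
| epsilon | 3.00 | 3.5 | 0.5 | 91.2 |
| epsilon | 6.00 | 5.5 | 0 | 85.3 |
| epsilon | 15.0 | 8.4 | 3.6 | 70.2 |
| epsilon | 40.0 | 12.4 | 9.3 | 44.2 |

(scatter of a reading: 0.5 percentage points)

* ratio of target to isomer of the product at 30 min
* ratio of target to isomer of the product at 5.0 h
* ratio of target to isomer of the product at 2.5 d
* which of target and isomer of the product there is more of at 2.5 d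

- a reading or a percentage of target counts all its forms, free or not

The quick number offered here is target at 2.5 d, the top of the last ratio. In the flask, w = 0.709 mM is the working catalyst, free catalyst charged minus impurity charged, on the supposition that each impurity removes one catalyst. Suppose further that target holds most of w (product inhibition), so that free catalyst goes as w over c(target). Putting that back into a rate proportional to free catalyst makes the square of c(target) grow as w times the time integral of c(starting material). With starting material as alike as in gamma and epsilon, the factor in target between these two runs should then be the root of the factor in w, 1.42. From epsilon, this rule gives gamma 8.75% at 40.0 h, against 8.6% read.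

Read as first order, epsilon's starting material falls at 0.0204 h⁻¹, and on this rule, with the same fall taken for the flask, the integral raises target by a factor 1.12 from 40.0 h to 2.5 d. Scaled to the flask's w, the estimate made here for target is 14.9%.

The forecast gives ratios of 15, 7 and 0.95, with isomer of the product ahead and target near 14% against 14.9% here, on the ground that “That constant scales with catalyst minus impurity”.

The flask gives ratios of 47.1, 6.64 and 1.22, with target ahead at 15.5%, against 12.7% of isomer of the product.

    free catalyst + other conformer → free catalyst + isomer of the product (k = 0.270 M⁻¹ s⁻¹)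
    starting material ⇌ other conformer (K = 0.400, k = 1.60 × 10⁻⁶ s⁻¹)
    starting material + free catalyst → free catalyst + target (k = 0.0150 M⁻¹ s⁻¹)
    free catalyst + target ⇌ idle complex, settled at all times (K = 240 M⁻¹)
    starting material → uncatalysed product (k = 3.10 × 10⁻⁶ s⁻¹)
    free catalyst + impurity → spent catalyst (k = 23.0 M⁻¹ s⁻¹)

In the flask at 2.5 d, spent catalyst holds 11.4% of the catalyst charged, while free catalyst 5.63% and idle complex 83.0% together hold 88.6%, and w over the charge is 88.6%. The neighbouring flask, with 3.6 × 10⁻⁴ M of impurity, has w = 0.440 mM. The same root scaling from 14.9% gives an estimate for target of 11.8%. That flask holds 12.2% of target, all its forms counted, at 2.50 d, with a ratio of target to isomer of the product of 1.04.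

The numbers in the tables are simulated from invented constants, and the scatter is random.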